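# Total synthesis of (−)-incarvillateine (CNP0283097.2)

## Retrosynthetic overview
1. The two acyl C–O ester bonds are cut last. This gives two molecules of (−)-incarvilline and one phenol-capped α-truxillic diacid (ring C, cyclobutane).
2. Ring C comes from a lattice-controlled head-to-tail [2+2] photodimerisation of crystalline O-tosylferulic acid.
3. Ring B (piperidine) is closed in one flask. A CuH anti-Markovnikov hydroamination with a MeNH donor makes C3–N and sets C4, and lactamisation then makes C1–N.
4. Ring A (cyclopentane, centres C4a, C6, C7, C7a) comes from Favorskii contraction of the chlorohydrin ether of (R)-carvone epoxide.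
5. Ring order: A (step 3), B (step 4), C (step 7, parallel branch), then union by double esterification (step 8).

Assumption: (S)-DTBM-SEGPHOS is taken as the ligand antipode that delivers hydride to the Re face of C4 (quadrant model; both antipodes are commercial and the one giving 4R is meant), and the THP acetal carbon, an epimer mixture removed in step 5, is left undefined in all SMILES.

Atom labels: carvone numbering for 1–4; incarvilline numbering (C1, N2, C3, C4, C4a, C5, C6, C7, C7a) from 5 on.

## Route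

Step 1
Reactants: 1 (R)-(−)-carvone
Product: 2 carvone epoxide (1R,4R,6R)-1-methyl-4-(prop-1-en-2-yl)-7-oxabicyclo[4.1.0]heptan-2-one
Conditions: 30% aq H2O2, NaOH (0.3 equiv), MeOH, 0 °C to rt
Reagents that add atoms: hydrogen peroxide, OO
Why: Weitz–Scheffer nucleophilic epoxidation touches only the enone C=C, and axial attack of HOO− anti to the C5 isopropenyl group places the oxirane trans to it, which fixes the future C6–O configuration.

Step 2
Reactants: 2 carvone epoxide
Product: 4 THP ether (2S,3R,5R)-2-chloro-2-methyl-3-(oxan-2-yloxy)-5-(prop-1-en-2-yl)cyclohexan-1-one, via chlorohydrin 3 (not isolated)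
Conditions: LiCl, TFA, THF, 0 °C to rt; then DHP, PPTS (5 mol%), rt
Reagents that add atoms: lithium chloride, [Li+].[Cl-]; 3,4-dihydro-2H-pyran, C1=COCCC1
Why: HCl made in situ opens the protonated oxirane by SN2 attack of chloride at the α-carbon C2 (trans-diaxial Fürst–Plattner epoxide opening), which inverts C2 and keeps the C3–O bond, and acid-catalysed tetrahydropyranylation in the same flask caps the hydroxyl that would otherwise re-close the epoxide under base.

Step 3
Reactants: 4 THP ether
Product: 6 methyl (1R,2S,3R,5R)-2-methyl-3-(oxan-2-yloxy)-5-(prop-1-en-2-yl)cyclopentane-1-carboxylate, via cyclopropanone 5 (not isolated)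
Conditions: NaOMe, MeOH, 0 °C to rt
Reagents that add atoms: sodium methoxide, [Na+].[O-]C
Why: Favorskii rearrangement, in which the C6 enolate displaces the axial chloride with inversion to give cyclopropanone 5 with its carbonyl bridge on the isopropenyl face, and methoxide opens it toward the carbanion next to the C–OTHP carbon, protonated with retention, so that C7a (ester cis to isopropenyl) and C7 (methyl trans to ester, cis to OTHP) are set stereospecifically.

Step 4
Reactants: 6 cyclopentane ester; 7 N-methyl-O-benzoylhydroxylamine hydrochloride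
Product: 9 lactam (4R,4aS,6R,7S,7aR)-2,4,7-trimethyl-6-(oxan-2-yloxy)octahydro-1H-cyclopenta[c]pyridin-1-one, via amino ester 8 (not isolated)
Conditions: Cu(OAc)2 (5 mol%), (S)-DTBM-SEGPHOS (5.5 mol%), PPh3 (10 mol%), (MeO)2MeSiH (4 equiv), THF, 40 °C; 7 (2 equiv, free-based with aq NaHCO3, cold THF solution added over 12 h); then MeOH, 65 °C
Reagents that add atoms: N-methyl-O-benzoylhydroxylamine hydrochloride (7), CNOC(=O)c1ccccc1.Cl
Why: Proposed new method: ligated CuH (from Cu(OAc)2 and the silane) adds across the 1,1-disubstituted alkene with copper on the CH2 terminus and hydride on C4, the ligand reading the large methyl-versus-cyclopentyl size contrast and delivering hydride to the Re face (sets 4R); the primary alkylcopper is aminated at nitrogen of MeNH–OBz, kept dilute by slow addition so that its reduction by CuH, N–H protonolysis of the alkylcopper and benzoyl transfer to the product amine cannot compete; copper benzoate is turned over by the silane, and the secondary amine, held cis-1,2 to the ester, closes the six-membered lactam on warming; the closest known reaction type is CuH-catalysed anti-Markovnikov hydroamination of 1,1-disubstituted alkenes with N,N-dialkyl-O-benzoylhydroxylamines, and new are the N–H methylamine donor on an unactivated alkene and the coupled lactamisation that makes both C–N bonds of ring B in one flask.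

Step 5
Reactants: 9 lactam
Product: 11 (−)-incarvilline (4R,4aS,6R,7S,7aR)-2,4,7-trimethyloctahydro-1H-cyclopenta[c]pyridin-6-ol, via O-THP-incarvilline 10 (not isolated)
Conditions: LiAlH4, THF, 65 °C; then 3 M aq HCl, rt, 2 h; NaOH work-up
Reagents that add atoms: none
Why: Hydride reduction of the tertiary lactam to the amine touches no stereocentre, and the acidic quench hydrolyses the THP acetal in the same flask.

Step 6
Reactants: 12 trans-ferulic acid
Product: 13 O-tosylferulic acid (E)-3-[3-methoxy-4-(tosyloxy)phenyl]prop-2-enoic acid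
Conditions: TsCl, aq NaOH, THF, 0 °C to rt; then aq HCl; recrystallise from EtOH
Reagents that add atoms: p-toluenesulfonyl chloride, Cc1ccc(cc1)S(=O)(=O)Cl
Why: Schotten–Baumann sulfonylation caps the phenoxide, and any mixed carboxylic–sulfonic anhydride is hydrolysed back by the aqueous base.

Step 7
Reactants: 13 O-tosylferulic acid (two molecules)
Product: 14 di-O-tosyl α-truxillic diacid 2,4-bis[3-methoxy-4-(tosyloxy)phenyl]cyclobutane-1,3-dicarboxylic acid (centrosymmetric; aryls mutually trans; carboxyls mutually trans)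
Conditions: hν (high-pressure mercury lamp, Pyrex), powdered crystals, rt, periodic remixing
Reagents that add atoms: none
Why: Topochemical [2+2] photocycloaddition, in which inversion-related head-to-tail pairs of the E-acid with C=C contacts below about 4.2 Å allow only the α-truxillic dimer, so that alkene geometry and lattice symmetry set all four ring C centres.

Step 8
Reactants: 14 di-O-tosyl α-truxillic diacid; 11 (−)-incarvilline (2.3 equiv)
Product: 16 di-O-tosylincarvillateine, via monoester acid 15 (not isolated)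
Conditions: EDC·HCl (3 equiv), DMAP (3 equiv), CH2Cl2, 0 °C to rt
Reagents that add atoms: none
Why: Steglich esterification forms both acyl C–O bonds with retention at C6 because the C6–O bond is never broken, and since the two carboxyls of 14 are enantiotopic both possible monoesters converge on one diester.

Step 9
Reactants: 16 di-O-tosylincarvillateine
Product: 17 (−)-incarvillateine
Conditions: sodium amalgam (6 wt% Na in Hg), Na2HPO4, MeOH, rt; aq NH4Cl
Reagents that add atoms: none
Why: Single-electron reductive cleavage of the aryl sulfonate S–O bonds frees both phenols, while the buffered medium leaves the hindered alkyl esters, the tertiary amines and the cyclobutane untouched.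

## Compound list
1 | (R)-(−)-carvone | CC1=CC[C@H](CC1=O)C(C)=C | starting material
2 | (1R,4R,6R)-1-methyl-4-(prop-1-en-2-yl)-7-oxabicyclo[4.1.0]heptan-2-one (oxirane trans to isopropenyl) | C[C@@]12O[C@@H]1C[C@@H](C(C)=C)CC2=O | intermediate
3 | (2S,3R,5R)-2-chloro-3-hydroxy-2-methyl-5-(prop-1-en-2-yl)cyclohexan-1-one | C[C@]1(Cl)[C@H](O)C[C@@H](C(C)=C)CC1=O | intermediate
4 | (2S,3R,5R)-2-chloro-2-methyl-3-(oxan-2-yloxy)-5-(prop-1-en-2-yl)cyclohexan-1-one | C[C@]1(Cl)[C@H](OC2CCCCO2)C[C@@H](C(C)=C)CC1=O | intermediate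
5 | (1R,2R,4R,5R)-1-methyl-2-(oxan-2-yloxy)-4-(prop-1-en-2-yl)bicyclo[3.1.0]hexan-6-one (carbonyl bridge on the isopropenyl face) | C1CCCC(O1)O[C@@H]2C[C@@H](C(C)=C)[C@H]3C(=O)[C@@]23C | intermediate
6 | methyl (1R,2S,3R,5R)-2-methyl-3-(oxan-2-yloxy)-5-(prop-1-en-2-yl)cyclopentane-1-carboxylate | C1CCCC(O1)O[C@@H]2C[C@@H](C(C)=C)[C@@H](C(=O)OC)[C@@H]2C | intermediate
7 | N-methyl-O-benzoylhydroxylamine hydrochloride | CNOC(=O)c1ccccc1.Cl | starting material
8 | methyl (1R,2S,3R,5S)-2-methyl-5-[(2R)-1-(methylamino)propan-2-yl]-3-(oxan-2-yloxy)cyclopentane-1-carboxylate | C1CCCC(O1)O[C@@H]2C[C@@H]([C@@H](C)CNC)[C@@H](C(=O)OC)[C@@H]2C | intermediate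
9 | (4R,4aS,6R,7S,7aR)-2,4,7-trimethyl-6-(oxan-2-yloxy)octahydro-1H-cyclopenta[c]pyridin-1-one (cis-fused) | C1CCCC(O1)O[C@@H]2C[C@@H]3[C@@H](C(=O)N(C)C[C@@H]3C)[C@@H]2C | intermediate
10 | O-THP-incarvilline | C1CCCC(O1)O[C@@H]2C[C@@H]3[C@@H](CN(C)C[C@@H]3C)[C@@H]2C | intermediate
11 | (−)-incarvilline, (4R,4aS,6R,7S,7aR)-2,4,7-trimethyloctahydro-1H-cyclopenta[c]pyridin-6-ol | O[C@@H]1C[C@@H]2[C@@H](CN(C)C[C@@H]2C)[C@@H]1C | intermediate
12 | trans-ferulic acid | COc1cc(/C=C/C(=O)O)ccc1O | starting material
13 | O-tosylferulic acid | COc1cc(/C=C/C(=O)O)ccc1OS(=O)(=O)c1ccc(C)cc1 | intermediate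
14 | di-O-tosyl-4,4'-dihydroxy-3,3'-dimethoxy-α-truxillic acid | COc1cc([C@H]2[C@H](C(=O)O)[C@H](c3ccc(OS(=O)(=O)c4ccc(C)cc4)c(OC)c3)[C@H]2C(=O)O)ccc1OS(=O)(=O)c1ccc(C)cc1 | intermediate
15 | monoester of 14 with 11 (either enantiotopic carboxyl reacts; one diastereomer drawn; both lead to 16) | COc1cc([C@H]2[C@H](C(=O)O[C@@H]3C[C@@H]4[C@@H](CN(C)C[C@@H]4C)[C@@H]3C)[C@H](c3ccc(OS(=O)(=O)c4ccc(C)cc4)c(OC)c3)[C@H]2C(=O)O)ccc1OS(=O)(=O)c1ccc(C)cc1 | intermediate
16 | di-O-tosylincarvillateine | COc1cc([C@H]2[C@H](C(=O)O[C@@H]3C[C@@H]4[C@@H](CN(C)C[C@@H]4C)[C@@H]3C)[C@H](c3ccc(OS(=O)(=O)c4ccc(C)cc4)c(OC)c3)[C@H]2C(=O)O[C@@H]2C[C@@H]3[C@@H](CN(C)C[C@@H]3C)[C@@H]2C)ccc1OS(=O)(=O)c1ccc(C)cc1 | intermediate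
17 | (−)-incarvillateine | COc1cc([C@H]2[C@H](C(=O)O[C@@H]3C[C@@H]4[C@@H](CN(C)C[C@@H]4C)[C@@H]3C)[C@H](c3ccc(O)c(OC)c3)[C@H]2C(=O)O[C@@H]2C[C@@H]3[C@@H](CN(C)C[C@@H]3C)[C@@H]2C)ccc1O | target

## Step count and risks
Total steps: 9. Longest linear sequence: 7 (steps 1, 2, 3, 4, 5, 8, 9).

**Step 4 (the new step).**
- Risks:
  - The N–H donor may be reduced by CuH, or may rearrange (O to N benzoyl shift), faster than the hindered alkene is hydrocuprated.
  - Protonolysis of the alkylcopper would give the isopropyl by-product.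
  - The product amine could be benzoylated by the donor.
- Fallback (known chemistry): it sets out from 6 and comes back at 10.
  - Hydroboration–oxidation of 6 (9-BBN, THF; then NaBO3·4H2O) gives the hydroxy ester F1. C4 is under substrate control only, and the epimers are separated by chromatography.
  - LiAlH4 reduces F1 to the diol F2.
  - MsCl and Et3N convert F2 into the dimesylate F3.
  - Heating F3 with MeNH2 in EtOH (sealed tube, 70 °C) closes ring B by double SN2 N-alkylation and gives 10.
  - Compound 10 is hydrolysed with aq HCl as in step 5.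

**Step 8.**
- Risks:
  - The second acylation of a hindered alcohol by a hindered acid may be slow.
  - N-acylurea may form.
  - The cyclobutane α-carbons may epimerise.
- Fallback: it sets out from 11 and comes back at 16.
  - Swern oxidation of 11 gives the ketone F4.
  - NaBH4 in MeOH attacks F4 from the convex face and gives 6-epi-incarvilline F5.
  - A double Mitsunobu reaction of 14 with F5 (PPh3, DIAD, THF) makes the alkyl C6–O bonds with inversion and gives 16.

**Step 7.**
- Risks:
  - The outcome depends on the crystal form.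
  - Light penetration limits conversion on scale.
- Fallback: it sets out from 12 and comes back at 17. It changes the lattice and the end game.
  - Ac2O and pyridine give O-acetylferulic acid F6.
  - Solid-state irradiation of its crystals gives the di-O-acetyl α-truxillic diacid F7.
  - (COCl)2 with catalytic DMF gives the bis(acid chloride) F8.
  - F8 acylates 11 in pyridine and CH2Cl2 to give di-O-acetylincarvillateine F9. DMAP is left out to avoid acetyl transfer.
  - K2CO3 in MeOH at 0 °C removes the aryl acetates and gives 17.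

## Further compounds
F1 | step 4 | methyl (1R,2S,3R,5S)-5-[(2R)-1-hydroxypropan-2-yl]-2-methyl-3-(oxan-2-yloxy)cyclopentane-1-carboxylate | C1CCCC(O1)O[C@@H]2C[C@@H]([C@@H](C)CO)[C@@H](C(=O)OC)[C@@H]2C
F2 | step 4 | diol, F1 with the ester reduced to CH2OH (configuration unchanged) | C1CCCC(O1)O[C@@H]2C[C@@H]([C@@H](C)CO)[C@@H](CO)[C@@H]2C
F3 | step 4 | dimesylate of F2 | C1CCCC(O1)O[C@@H]2C[C@@H]([C@@H](C)COS(C)(=O)=O)[C@@H](COS(C)(=O)=O)[C@@H]2C
F4 | step 8 | (4R,4aS,7S,7aR)-2,4,7-trimethyloctahydro-6H-cyclopenta[c]pyridin-6-one | O=C1C[C@@H]2[C@@H](CN(C)C[C@@H]2C)[C@@H]1C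
F5 | step 8 | 6-epi-incarvilline, (4R,4aS,6S,7S,7aR)-2,4,7-trimethyloctahydro-1H-cyclopenta[c]pyridin-6-ol | O[C@H]1C[C@@H]2[C@@H](CN(C)C[C@@H]2C)[C@@H]1C
F6 | step 7 | O-acetylferulic acid | COc1cc(/C=C/C(=O)O)ccc1OC(C)=O
F7 | step 7 | di-O-acetyl-4,4'-dihydroxy-3,3'-dimethoxy-α-truxillic acid | COc1cc([C@H]2[C@H](C(=O)O)[C@H](c3ccc(OC(C)=O)c(OC)c3)[C@H]2C(=O)O)ccc1OC(C)=O
F8 | step 7 | bis(acid chloride) of F7 | COc1cc([C@H]2[C@H](C(=O)Cl)[C@H](c3ccc(OC(C)=O)c(OC)c3)[C@H]2C(=O)Cl)ccc1OC(C)=O
F9 | step 7 | di-O-acetylincarvillateine | COc1cc([C@H]2[C@H](C(=O)O[C@@H]3C[C@@H]4[C@@H](CN(C)C[C@@H]4C)[C@@H]3C)[C@H](c3ccc(OC(C)=O)c(OC)c3)[C@H]2C(=O)O[C@@H]2C[C@@H]3[C@@H](CN(C)C[C@@H]3C)[C@@H]2C)ccc1OC(C)=O
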